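The route rests on opening the C5–C10 bond of the cyclohexane (ring A). C10 (quaternary, methyl and vinyl) and C5 (methine bearing the 2-propenal unit) form a 1,2-dialkenylcyclohexane, the retron of a Cope rearrangement. The precursor is a ten-membered germacra-1(10),4-dien-12,8-olide carrying the C6 angelate, the C9 hydroxyl and a C15 alcohol. Oxidation of C15 to the enal triggers a chair [3,3] shift that breaks C2–C3, closes ring A and sets C5 and C10 together, with the trans-fused butyrolactone (ring B) choosing the face. The macrocycle arises by an indium Barbier closure of C6–C7 in an open chain whose C8/C9 pair comes from an anti glycolate aldol.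

Key step: step 14

Remark on the chemistry:
- Germacrane numbering is kept for all compounds. C10 is the quaternary carbon, C9 the carbinol, C8 and C7 the lactone fusion carbons, C6 the angelate carbon and C5 the ring methine. C1=C2 is the vinyl group, C3=C4–C15 the propenal, C11–C13 the methylene-lactone carbons and C14 the methyl.
- The descriptor 4Z in the macrocycles follows from the CIP rank of C15. The ring bonds to C3 and C6 are trans across C4=C5.
- TBS = tert-butyldimethylsilyl, TBDPS = tert-butyldiphenylsilyl.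
- Compounds 1, 4, 8 and 18 are taken as catalogue chemicals.

Step 1
Reactants: 1 tert-butyl(prop-2-yn-1-yloxy)diphenylsilane; 2 methyl chloroformate
Product: 3 methyl 4-[(tert-butyldiphenylsilyl)oxy]but-2-ynoate
Conditions: n-BuLi, THF, −78 °C; then 2, −78 °C to 0 °C
Reagents that add atoms: none
Why: Acylation of a lithium acetylide with a chloroformate is a standard route to 2-ynoates and involves no stereocentre.

Step 2
Reactants: 3 methyl 4-[(tert-butyldiphenylsilyl)oxy]but-2-ynoate; 4 but-3-en-1-ylmagnesium bromide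
Product: 5 methyl (2Z)-3-{[(tert-butyldiphenylsilyl)oxy]methyl}hepta-2,6-dienoate
Conditions: 4, CuBr·SMe2, THF, −40 °C; then 3, −78 °C; sat. aq. NH4Cl at −78 °C
Reagents that add atoms: none
Why: Syn-carbocupration of a 2-ynoate puts the butenyl group and copper on the same side, and cold protonation keeps that geometry, so C3 ends trans to C6 and the C15 arm cis to the ester.

Step 3
Reactants: 5 methyl (2Z)-3-{[(tert-butyldiphenylsilyl)oxy]methyl}hepta-2,6-dienoate; 6 methacrolein
Product: 7 methyl (2Z,6E)-3-{[(tert-butyldiphenylsilyl)oxy]methyl}-7-methyl-8-oxoocta-2,6-dienoate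
Conditions: second-generation Hoveyda–Grubbs catalyst (cat.), excess 6, CH2Cl2, 40 °C
Reagents that add atoms: none
Why: Olefin cross-metathesis of a terminal alkene with methacrolein is known to favour the (E)-2-methyl-2-enal, which installs the C1=C10 geometry, while the trisubstituted enoate stays inert.

Step 4
Reactants: 7 methyl (2Z,6E)-3-{[(tert-butyldiphenylsilyl)oxy]methyl}-7-methyl-8-oxoocta-2,6-dienoate; 8 (5R,6R)-5,6-dimethoxy-5,6-dimethyl-1,4-dioxan-2-one
Product: 9 methyl (2Z,6E,8S)-8-[(2S,5R,6R)-5,6-dimethoxy-5,6-dimethyl-3-oxo-1,4-dioxan-2-yl]-8-hydroxy-7-methyl-3-{[(tert-butyldiphenylsilyl)oxy]methyl}octa-2,6-dienoate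
Conditions: LiN(SiMe3)2, THF, −78 °C; then 7, −78 °C; AcOH quench at −78 °C
Reagents that add atoms: none
Why: In this lithium enolate aldol addition of a diacetal-protected glycolate, the ring-locked E(O)-enolate reacts through a closed chair to give the anti C8/C9 pair, and the axial methoxy group on C5 of the dioxanone (1,3-diaxial to the attacked carbon) blocks one face and fixes the absolute sense.

Step 5
Reactants: 9 aldol adduct
Product: 10 dimethyl (2S,3S,4E,8Z)-2,3-dihydroxy-4-methyl-8-{[(tert-butyldiphenylsilyl)oxy]methyl}deca-4,8-dienedioate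
Conditions: HCl (cat.), MeOH, rt
Reagents that add atoms: methanol CO
Why: Acid-catalysed lactone methanolysis and transacetalisation release the anti-diol methyl ester, and the acid-stable primary TBDPS ether, chosen for this step, and both stereocentres should stay untouched.

Step 6
Reactants: 10 anti-diol diester
Product: 11 dimethyl (2S,3S,4E,8Z)-2,3-bis[(tert-butyldimethylsilyl)oxy]-4-methyl-8-{[(tert-butyldiphenylsilyl)oxy]methyl}deca-4,8-dienedioate
Conditions: TBSOTf, 2,6-lutidine, CH2Cl2, 0 °C to rt
Reagents that add atoms: tert-butyldimethylsilyl trifluoromethanesulfonate CC(C)(C)[Si](C)(C)OS(=O)(=O)C(F)(F)F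
Why: Silyl ether formation with the triflate and a hindered base is strong enough for a vicinal secondary diol and too weakly basic to touch the α-stereocentre C8.

Step 7
Reactants: 11 bis-TBS diester
Product: 12 (2R,3S,4E,8Z)-2,3-bis[(tert-butyldimethylsilyl)oxy]-4-methyl-8-{[(tert-butyldiphenylsilyl)oxy]methyl}deca-4,8-diene-1,10-diol
Conditions: i-Bu2AlH (excess), CH2Cl2, −78 °C to −20 °C; aq. Rochelle salt
Reagents that add atoms: none
Why: Hydride reduction with i-Bu2AlH takes both the saturated and the conjugated ester to primary alcohols in 1,2-fashion without touching alkenes or silyl ethers.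

Step 8
Reactants: 12 diol
Product: 13 (2S,3S,4E,8Z)-2,3-bis[(tert-butyldimethylsilyl)oxy]-4-methyl-8-{[(tert-butyldiphenylsilyl)oxy]methyl}deca-4,8-dienedial
Conditions: TEMPO (cat.), PhI(OAc)2, CH2Cl2, rt
Reagents that add atoms: none
Why: Oxoammonium (TEMPO) oxidation converts both primary alcohols to aldehydes under near-neutral conditions that should not epimerise C8 or isomerise the C4=C5 enal.

Step 9
Reactants: 13 dialdehyde; 14 methyl acrylate
Product: 15 methyl (4R,5S,6E,10Z)-4,5-bis[(tert-butyldimethylsilyl)oxy]-3-hydroxy-6-methyl-2-methylidene-12-oxo-10-{[(tert-butyldiphenylsilyl)oxy]methyl}dodeca-6,10-dienoate (both C3 carbinol epimers)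
Conditions: DABCO, excess 14, MeOH (few equiv), rt
Reagents that add atoms: none
Why: In the Morita–Baylis–Hillman reaction only the unconjugated α-silyloxy aldehyde (C7) is electrophilic enough while the β,β-disubstituted enal (C6) is inert, and the new carbinol centre may form as a mixture because step 10 erases it.

Step 10
Reactants: 15 Morita–Baylis–Hillman adduct
Product: 16 methyl (2Z,4R,5S,6E,10Z)-2-(bromomethyl)-4,5-bis[(tert-butyldimethylsilyl)oxy]-6-methyl-12-oxo-10-{[(tert-butyldiphenylsilyl)oxy]methyl}dodeca-2,6,10-trienoate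
Conditions: NBS, Me2S, CH2Cl2, 0 °C to rt
Reagents that add atoms: N-bromosuccinimide O=C1CCC(=O)N1Br
Why: SN2′ bromination of a Morita–Baylis–Hillman alcohol through its alkoxysulfonium salt is known to give the (Z)-2-(bromomethyl)enoate, which places C8 cis to C13 as the next step requires.

Step 11
Reactants: 16 allylic bromide enal
Product: 17 methyl (1(10)E,4Z,6S,7S,8R,9S)-8,9-bis[(tert-butyldimethylsilyl)oxy]-15-[(tert-butyldiphenylsilyl)oxy]-6-hydroxygermacra-1(10),4,11(13)-trien-12-oate
Conditions: In powder, THF/H2O 4:1, 2 mM, syringe-pump addition of 16, rt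
Reagents that add atoms: none
Why: In this intramolecular Barbier allylation, a known way to close medium rings, the (Z)-2-(methoxycarbonyl)allylmetal adds through C7 in a closed Zimmerman–Traxler chair with the C5 alkenyl group equatorial and so gives the syn C6/C7 pair (6S,7S), while A(1,3) strain holds H8 in the alkene plane so that the aldehyde, delivered by the C9 tether, bonds to the C7 face anti to the C8 silyloxy group.

Step 12
Reactants: 17 macrocyclic hydroxy ester; 18 angelic acid
Product: 19 methyl (1(10)E,4Z,6S,7S,8R,9S)-6-angeloyloxy-8,9-bis[(tert-butyldimethylsilyl)oxy]-15-[(tert-butyldiphenylsilyl)oxy]germacra-1(10),4,11(13)-trien-12-oate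
Conditions: 18, 2,4,6-trichlorobenzoyl chloride, Et3N, toluene, rt; then 17, 75 °C
Reagents that add atoms: none
Why: Yamaguchi-type mixed-anhydride esterification without a nucleophilic catalyst is the established way to make angelates of hindered alcohols without Z-to-E isomerisation, and it retains the C6 configuration.

Step 13
Reactants: 19 angelate
Product: 21 (1(10)E,4Z,6S,7S,8R,9S)-6-angeloyloxy-9,15-dihydroxygermacra-1(10),4,11(13)-trien-12,8-olide, via triol methyl ester 20 (not isolated)
Conditions: HF·pyridine, pyridine, THF, 0 °C to rt; aq. NaHCO3 work-up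
Reagents that add atoms: none
Why: Buffered fluoride desilylation frees the three hydroxyl groups, and the C8 hydroxyl then lactonises 5-exo-trig onto the C12 ester to give the trans-fused γ-lactone in preference to a six-membered lactone from O9.

Step 14
Reactants: 21 germacranolide diol
Product: 23 (5R,6S,7S,8R,9S,10S)-6-angeloyloxy-9-hydroxy-15-oxoelema-1,3,11(13)-trien-12,8-olide (target), via 15-oxogermacranolide 22 (not isolated)
Conditions: TEMPO (cat.), PhI(OAc)2 (slight excess), CH2Cl2, 0 °C to rt; aq. NaHCO3 wash, then toluene, 80 °C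
Reagents that add atoms: none
Why: TEMPO/PhI(OAc)2 oxidises the primary allylic C15 alcohol faster than the secondary C9 alcohol and gives enal 22, whose 1,5-diene C10=C1–C2–C3–C4=C5 undergoes a thermal Cope rearrangement in which C2–C3 breaks as C5–C10 forms. The closest known reaction type is the germacrane-to-elemane Cope rearrangement, which a formyl group on C4 is known to ease and to drive forward. Ring A closes by a transannular [3,3] shift that contracts the ten-membered ring to six through a chair transition state. Because the ring bonds are trans across both alkenes, C9 and C6 sit equatorial and C14 and H5 axial in that chair, which fixes the methyl group and H5 anti and so relates C10 to C5. The absolute sense comes from ring B, since only the chair that keeps the lactone bonds at C7 and C8 diequatorial is reachable, and this puts C14 on the same face as C11 (10S,5R). The step needs chemoselective oxidation and a product-side equilibrium: the first rests on the primary-over-secondary preference of the oxoammonium salt, the second on release of ten-ring strain with enal conjugation retained (C4=C5–CHO becomes C3=C4–CHO).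

Compound list
1 | tert-butyl(prop-2-yn-1-yloxy)diphenylsilane | C#CCO[Si](c1ccccc1)(c1ccccc1)C(C)(C)C | starting material
2 | methyl chloroformate | COC(=O)Cl | starting material
3 | methyl 4-[(tert-butyldiphenylsilyl)oxy]but-2-ynoate | COC(=O)C#CCO[Si](c1ccccc1)(c1ccccc1)C(C)(C)C | intermediate
4 | but-3-en-1-ylmagnesium bromide | C=CCC[Mg]Br | starting material
5 | methyl (2Z)-3-{[(tert-butyldiphenylsilyl)oxy]methyl}hepta-2,6-dienoate | C=CCC/C(CO[Si](c1ccccc1)(c1ccccc1)C(C)(C)C)=C/C(=O)OC | intermediate
6 | methacrolein | C=C(C)C=O | starting material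
7 | methyl (2Z,6E)-3-{[(tert-butyldiphenylsilyl)oxy]methyl}-7-methyl-8-oxoocta-2,6-dienoate | O=C/C(C)=C/CC/C(CO[Si](c1ccccc1)(c1ccccc1)C(C)(C)C)=C/C(=O)OC | intermediate
8 | (5R,6R)-5,6-dimethoxy-5,6-dimethyl-1,4-dioxan-2-one | O=C1CO[C@@](C)(OC)[C@](C)(OC)O1 | starting material
9 | anti aldol adduct, methyl (2Z,6E,8S)-8-[(2S,5R,6R)-5,6-dimethoxy-5,6-dimethyl-3-oxo-1,4-dioxan-2-yl]-8-hydroxy-7-methyl-3-{[(tert-butyldiphenylsilyl)oxy]methyl}octa-2,6-dienoate | O=C1O[C@@](C)(OC)[C@](C)(OC)O[C@H]1[C@@H](O)/C(C)=C/CC/C(CO[Si](c1ccccc1)(c1ccccc1)C(C)(C)C)=C/C(=O)OC | intermediate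
10 | dimethyl (2S,3S,4E,8Z)-2,3-dihydroxy-4-methyl-8-{[(tert-butyldiphenylsilyl)oxy]methyl}deca-4,8-dienedioate | COC(=O)[C@@H](O)[C@@H](O)/C(C)=C/CC/C(CO[Si](c1ccccc1)(c1ccccc1)C(C)(C)C)=C/C(=O)OC | intermediate
11 | dimethyl (2S,3S,4E,8Z)-2,3-bis[(tert-butyldimethylsilyl)oxy]-4-methyl-8-{[(tert-butyldiphenylsilyl)oxy]methyl}deca-4,8-dienedioate | COC(=O)[C@@H](O[Si](C)(C)C(C)(C)C)[C@@H](O[Si](C)(C)C(C)(C)C)/C(C)=C/CC/C(CO[Si](c1ccccc1)(c1ccccc1)C(C)(C)C)=C/C(=O)OC | intermediate
12 | (2R,3S,4E,8Z)-2,3-bis[(tert-butyldimethylsilyl)oxy]-4-methyl-8-{[(tert-butyldiphenylsilyl)oxy]methyl}deca-4,8-diene-1,10-diol | OC[C@@H](O[Si](C)(C)C(C)(C)C)[C@@H](O[Si](C)(C)C(C)(C)C)/C(C)=C/CC/C(CO[Si](c1ccccc1)(c1ccccc1)C(C)(C)C)=C/CO | intermediate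
13 | (2S,3S,4E,8Z)-2,3-bis[(tert-butyldimethylsilyl)oxy]-4-methyl-8-{[(tert-butyldiphenylsilyl)oxy]methyl}deca-4,8-dienedial | O=C[C@@H](O[Si](C)(C)C(C)(C)C)[C@@H](O[Si](C)(C)C(C)(C)C)/C(C)=C/CC/C(CO[Si](c1ccccc1)(c1ccccc1)C(C)(C)C)=C/C=O | intermediate
14 | methyl acrylate | C=CC(=O)OC | starting material
15 | Morita–Baylis–Hillman adduct, methyl (4R,5S,6E,10Z)-4,5-bis[(tert-butyldimethylsilyl)oxy]-3-hydroxy-6-methyl-2-methylidene-12-oxo-10-{[(tert-butyldiphenylsilyl)oxy]methyl}dodeca-6,10-dienoate, both C3 epimers | C=C(C(=O)OC)C(O)[C@@H](O[Si](C)(C)C(C)(C)C)[C@@H](O[Si](C)(C)C(C)(C)C)/C(C)=C/CC/C(CO[Si](c1ccccc1)(c1ccccc1)C(C)(C)C)=C/C=O | intermediate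
16 | methyl (2Z,4R,5S,6E,10Z)-2-(bromomethyl)-4,5-bis[(tert-butyldimethylsilyl)oxy]-6-methyl-12-oxo-10-{[(tert-butyldiphenylsilyl)oxy]methyl}dodeca-2,6,10-trienoate | BrC/C(C(=O)OC)=C\[C@@H](O[Si](C)(C)C(C)(C)C)[C@@H](O[Si](C)(C)C(C)(C)C)/C(C)=C/CC/C(CO[Si](c1ccccc1)(c1ccccc1)C(C)(C)C)=C/C=O | intermediate
17 | methyl (1(10)E,4Z,6S,7S,8R,9S)-8,9-bis[(tert-butyldimethylsilyl)oxy]-15-[(tert-butyldiphenylsilyl)oxy]-6-hydroxygermacra-1(10),4,11(13)-trien-12-oate | C/C1=C\CC/C(CO[Si](c2ccccc2)(c2ccccc2)C(C)(C)C)=C/[C@H](O)[C@H](C(=C)C(=O)OC)[C@@H](O[Si](C)(C)C(C)(C)C)[C@H]1O[Si](C)(C)C(C)(C)C | intermediate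
18 | angelic acid, (Z)-2-methylbut-2-enoic acid | C/C=C(/C)C(=O)O | starting material
19 | methyl (1(10)E,4Z,6S,7S,8R,9S)-6-angeloyloxy-8,9-bis[(tert-butyldimethylsilyl)oxy]-15-[(tert-butyldiphenylsilyl)oxy]germacra-1(10),4,11(13)-trien-12-oate | C/C1=C\CC/C(CO[Si](c2ccccc2)(c2ccccc2)C(C)(C)C)=C/[C@H](OC(=O)/C(C)=C\C)[C@H](C(=C)C(=O)OC)[C@@H](O[Si](C)(C)C(C)(C)C)[C@H]1O[Si](C)(C)C(C)(C)C | intermediate
20 | triol methyl ester, compound 19 with all three silyl groups removed and configuration unchanged | C/C1=C\CC/C(CO)=C/[C@H](OC(=O)/C(C)=C\C)[C@H](C(=C)C(=O)OC)[C@@H](O)[C@H]1O | intermediate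
21 | (1(10)E,4Z,6S,7S,8R,9S)-6-angeloyloxy-9,15-dihydroxygermacra-1(10),4,11(13)-trien-12,8-olide | C/C1=C\CC/C(CO)=C/[C@H](OC(=O)/C(C)=C\C)[C@@H]2C(=C)C(=O)O[C@H]2[C@H]1O | intermediate
22 | (1(10)E,4Z,6S,7S,8R,9S)-6-angeloyloxy-9-hydroxy-15-oxogermacra-1(10),4,11(13)-trien-12,8-olide | C/C1=C\CC/C(C=O)=C/[C@H](OC(=O)/C(C)=C\C)[C@@H]2C(=C)C(=O)O[C@H]2[C@H]1O | intermediate
23 | (5R,6S,7S,8R,9S,10S)-6-angeloyloxy-9-hydroxy-15-oxoelema-1,3,11(13)-trien-12,8-olide | C=C[C@]1(C)[C@H](O)[C@@H]2OC(=O)C(=C)[C@H]2[C@@H](OC(=O)/C(C)=C\C)[C@H]1C(=C)C=O | target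

Total step count: 14. Longest linear sequence: 14 (from 1).

Steps most likely to fail

Step 11 (ring closure).
- Closure of the ten-membered ring may be outrun by oligomerisation, by protonolysis of the allylmetal or by 1,4-elimination of the C8 silyloxy group. Facial selectivity at C7 may also be poor.
- The fallback sets out from 15 and comes back at 17.
- Acetylation (Ac2O, pyridine, cat. DMAP, CH2Cl2) should give the Morita–Baylis–Hillman acetate F1.
- Slow addition of this acetate to Pd(PPh3)4 (cat.) and indium monoiodide (InI) in dry THF ionises it to a π-allylpalladium complex.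
- Reductive transmetalation then produces the allylindium nucleophile catalytically, in low stationary concentration and without a proton source, and it closes to 17.

Step 12 (angelate).
- Slow acylation of the hindered C6 alcohol may let lactonisation of O6 onto the C12 ester compete. Z-to-E isomerisation of the angeloyl unit is a second possible loss.
- The fallback sets out from 17 and comes back at 19. It builds the Z-alkene on the molecule instead of transferring it.
- Esterification with 2-[bis(2,2,2-trifluoroethoxy)phosphoryl]propanoic acid (EDC·HCl, DMAP, CH2Cl2, rt) should give the phosphonopropionate ester F2.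
- A Still–Gennari olefination (KN(SiMe3)2, 18-crown-6, THF, −78 °C, then acetaldehyde) then delivers the (Z)-2-methylbut-2-enoate 19.

Step 9 (Morita–Baylis–Hillman reaction).
- Slow addition to the aldehyde flanked by two silyloxy groups may allow amine-induced epimerisation at C8 or loss of the aldehyde.
- The fallback sets out from 13 and comes back at 15. It replaces amine catalysis by a preformed nucleophile.
- Hydroalumination of methyl propiolate (i-Bu2AlH, HMPA, THF, 0 °C) gives [1-(methoxycarbonyl)vinyl]diisobutylaluminium.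
- This reagent should add at −78 °C to the more electrophilic saturated aldehyde and give 15 directly, so no new compound arises (F0).

Further compounds
F1 | step 11 | Morita–Baylis–Hillman acetate, the C7 O-acetate of 15 | C=C(C(=O)OC)C(OC(C)=O)[C@@H](O[Si](C)(C)C(C)(C)C)[C@@H](O[Si](C)(C)C(C)(C)C)/C(C)=C/CC/C(CO[Si](c1ccccc1)(c1ccccc1)C(C)(C)C)=C/C=O
F2 | step 12 | phosphonopropionate ester, the C6 O-{2-[bis(2,2,2-trifluoroethoxy)phosphoryl]propanoate} of 17 | C/C1=C\CC/C(CO[Si](c2ccccc2)(c2ccccc2)C(C)(C)C)=C/[C@H](OC(=O)C(C)P(=O)(OCC(F)(F)F)OCC(F)(F)F)[C@H](C(=C)C(=O)OC)[C@@H](O[Si](C)(C)C(C)(C)C)[C@H]1O[Si](C)(C)C(C)(C)C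
F0 | step 9 | none | none
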